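**Strategy.** The target is cut at the bond between the carbinol carbon C6 of the perhydro-1-benzoxepine (numbering O1…C9a) and the two-carbon link: an acetylide of the cis-decalin adds to a benzoxepin-6-one. That ketone's carbocycle (C5a, C6, C7, C8, C9, C9a) is grown from a cyclopentanone: chloro(methyl)carbene adds to the silyl enol ether of a cis-fused cyclopenta[b]oxepinone and the chlorocyclopropane opens to the 2-methylcyclohexenone. The step exploits the quaternary, hydrogen-free ring-fusion carbon C5a beside the carbonyl: only one enol ether can form, so the new carbon C7, carrying its methyl, is inserted regiospecifically between C6 and C8 and arrives unsaturated for face-selective hydrogenation.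

Key step: step 6

Assumption: with the (R,S,S)-phosphoramidite of step 8 the alkenyl group is taken to reach the enone face that gives (3R)-14, the sense this ligand family shows with cyclohexenones; should it prove opposite, the (S,R,R)-ligand is used.
Assumption: the target is drawn as the free bis(hydrogen sulfate); it is liberated from its pyridinium salt by cation exchange and is best stored as the disodium salt.

**Step 1**
Reactants: 1 2-methylcyclopentane-1,3-dione; 2 acrolein
Product: 3 3-(1-methyl-2,5-dioxocyclopentyl)propanal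
Conditions: H2O, 20 °C
Reagents that add atoms: none
Why: Michael addition of the acidic 1,3-dione to acrolein needs no catalyst in water and stops at the mono-adduct because C2 becomes quaternary.

**Step 2**
Reactants: 3 3-(1-methyl-2,5-dioxocyclopentyl)propanal
Product: 4 2-methyl-2-(4-methylpent-3-en-1-yl)cyclopentane-1,3-dione
Conditions: i-PrPPh3I, n-BuLi, THF, 0 °C; then 3, −78 → 0 °C
Reagents that add atoms: isopropyltriphenylphosphonium iodide, CC(C)[P+](c1ccccc1)(c1ccccc1)c1ccccc1.[I-]
Why: Wittig olefination with the non-stabilised isopropylidene ylide should be far faster at the aldehyde than at the two hindered, α-quaternary ring ketones.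

**Step 3**
Reactants: 4 2-methyl-2-(4-methylpent-3-en-1-yl)cyclopentane-1,3-dione
Product: 5 (2S,3S)-3-hydroxy-2-methyl-2-(4-methylpent-3-en-1-yl)cyclopentan-1-one
Conditions: (R)-2-methyl-CBS-oxazaborolidine (20 mol%), catecholborane, PhNEt2, toluene, −78 → −40 °C
Reagents that add atoms: none
Why: Corey–Bakshi–Shibata reduction desymmetrises the prochiral dione: the (R)-catalyst selects one enantiotopic carbonyl (3S, quaternary carbon as the large group) and hydride arrives anti to the longer C2 chain, which fixes C2 (S) with the hydroxyl cis to the chain.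

**Step 4**
Reactants: 5 (2S,3S)-3-hydroxy-2-methyl-2-(4-methylpent-3-en-1-yl)cyclopentan-1-one
Product: 6 (5aS,8aS)-2,2,5a-trimethyloctahydro-6H-cyclopenta[b]oxepin-6-one
Conditions: TfOH (5 mol%), CH2Cl2 (dilute), 0 → 20 °C
Reagents that add atoms: none
Why: Brønsted-acid-catalysed Markovnikov hydroalkoxylation: the tertiary cation from the trisubstituted alkene is captured by the cis-disposed secondary hydroxyl (7-endo), closing the 2,2-dimethyloxepane cis-fused without touching a stereocentre.

**Step 5**
Reactants: 6 (5aS,8aS)-2,2,5a-trimethyloctahydro-6H-cyclopenta[b]oxepin-6-one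
Product: 7 {[(5aS,8aS)-2,2,5a-trimethyl-3,4,5,5a,8,8a-hexahydro-2H-cyclopenta[b]oxepin-6-yl]oxy}trimethylsilane
Conditions: Me3SiOTf, Et3N, CH2Cl2, 0 °C
Reagents that add atoms: trimethylsilyl trifluoromethanesulfonate, C[Si](C)(C)OS(=O)(=O)C(F)(F)F
Why: Soft enolisation and O-silylation; the quaternary C5a leaves C7 as the only enolisable position, so a single silyl enol ether should result.

**Step 6**
Reactants: 7 {[(5aS,8aS)-2,2,5a-trimethyl-3,4,5,5a,8,8a-hexahydro-2H-cyclopenta[b]oxepin-6-yl]oxy}trimethylsilane
Product: 9 (5aS,9aS)-2,2,5a,7-tetramethyl-3,4,5,5a,9,9a-hexahydro-1-benzoxepin-6(2H)-one, via chlorocyclopropane 8 (not isolated)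
Conditions: CH3CHCl2, n-BuLi, Et2O, −40 → 20 °C; then Et3N, toluene, 110 °C
Reagents that add atoms: 1,1-dichloroethane, CC(Cl)Cl
Why: Deprotonation of 1,1-dichloroethane and α-elimination give the chloro(methyl)carbenoid, which adds to the electron-rich C6=C7 bond of 7 to give cyclopropane 8; on heating, chloride departs with disrotatory opening of the cyclopropane bond shared with the five-membered ring, and the 2-silyloxyallyl cation loses Me3Si+ to chloride to give the 2-methylcyclohex-2-enone. The closest known reaction type is the halocarbene ring enlargement of cyclic silyl enol ethers to α-substituted cycloalkenones (one-carbon homologation). The only ring closed is the transient cyclopropane, by cheletropic [2+1] addition; the six-membered ring is not closed but arises from the five-membered one by two-electron electrocyclic cleavage of the internal cyclopropane bond. No stereocentre is formed, since the inserted carbon ends sp2 and the cyclopropane centres are destroyed, and C5a and C9a are untouched. The selectivity needed is regiochemical (new carbon between the carbonyl carbon and CH2, never next to C5a) and is secured by the hydrogen-free quaternary C5a, which allows only one enol ether. Only the endo-chloro cyclopropane can open directly, which the syn preference of chlorocarbenoids should favour; the exo-chloro isomer is expected to converge at 110 °C by ionisation and ion-pair return.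

**Step 7**
Reactants: 9 (5aS,9aS)-2,2,5a,7-tetramethyl-3,4,5,5a,9,9a-hexahydro-1-benzoxepin-6(2H)-one
Product: 10 (5aS,7R,9aS)-2,2,5a,7-tetramethyloctahydro-1-benzoxepin-6(2H)-one
Conditions: H2 (1 atm), Pd/C, EtOAc, 20 °C
Reagents that add atoms: none
Why: Heterogeneous hydrogenation should add H2 cis from the convex face of the cis-fused bicycle (the face of the angular methyl and the ring-fusion hydrogen), placing the new C7 methyl on the oxepane face (7R) under neutral conditions that do not epimerise the α-centre.

**Step 8**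
Reactants: 11 5-chloropent-1-yne; 12 2-methylcyclohex-2-en-1-one
Product: 14 (2RS,3R)-3-(5-chloropent-1-en-2-yl)-2-methylcyclohexan-1-one, via alkenylalane 13 (not isolated)
Conditions: i-Bu2AlH, Ni(dppp)Cl2 (3 mol%), THF, 0 → 20 °C; then 12, Cu(O2CC4H3S) (copper thiophene-2-carboxylate, 10 mol%), (R)-(1,1'-binaphthalene-2,2'-diyl) N,N-bis[(S)-1-phenylethyl]phosphoramidite (11 mol%), Et2O, −30 °C; aq. Rochelle salt
Reagents that add atoms: none
Why: Ni-catalysed α-selective hydroalumination gives the internal alkenylalane, and its Cu-catalysed asymmetric conjugate addition to the α-substituted cyclic enone (ligand control of the enone face) should set C3 (R); C2 is epimeric and inconsequential.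

**Step 9**
Reactants: 14 (2RS,3R)-3-(5-chloropent-1-en-2-yl)-2-methylcyclohexan-1-one
Product: 16 (4aS,8aR)-8a-methyl-5-methylideneoctahydronaphthalen-1(2H)-one, via potassium enolate 15 (not isolated)
Conditions: t-BuOK, t-BuOH/THF, 25 °C
Reagents that add atoms: none
Why: Equilibrating enolate formation followed by irreversible intramolecular 6-exo-tet alkylation at the methyl-bearing α-carbon (methylenecyclohexane annulation); a chair-like transition state with the tether axial on C3 should give the cis-fused decalone, the angular methyl cis to the ring-fusion hydrogen.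

**Step 10**
Reactants: 16 (4aS,8aR)-8a-methyl-5-methylideneoctahydronaphthalen-1(2H)-one
Product: 17 (4aS,5R,8aR)-5,8a-dimethyl-5-[(trimethylsilyl)ethynyl]octahydronaphthalen-1(2H)-one
Conditions: Fe(acac)3 (30 mol%), PhSiH3, PhSO2C≡CSiMe3, EtOH, 60 °C
Reagents that add atoms: phenyl 2-(trimethylsilyl)ethynyl sulfone, C[Si](C)(C)C#CS(=O)(=O)c1ccccc1
Why: Mukaiyama-type hydrogen-atom transfer from an iron hydride to the 1,1-disubstituted alkene gives the tertiary C5 radical (the exocyclic CH2 becomes the C5 methyl), which adds to the alkynyl sulfone and expels PhSO2 radical (radical hydroalkynylation); trapping on the convex face of the cis-decalin, syn to the angular methyl and ring-fusion hydrogen and anti to the axial C8a–C1 bond, should set C5 (R).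

**Step 11**
Reactants: 17 (4aS,5R,8aR)-5,8a-dimethyl-5-[(trimethylsilyl)ethynyl]octahydronaphthalen-1(2H)-one
Product: 19 (2RS,4aS,5R,8aR)-2,5,8a-trimethyl-5-[(trimethylsilyl)ethynyl]octahydronaphthalen-1(2H)-one, via lithium enolate 18 (not isolated)
Conditions: LDA, THF, −78 °C; MeI, −78 → 0 °C
Reagents that add atoms: iodomethane, CI
Why: Kinetic enolate alkylation; C8a is quaternary, so only C2 can be deprotonated and methylated (its configuration is irrelevant, C2 becomes sp2 in step 12).

**Step 12**
Reactants: 19 (2RS,4aS,5R,8aR)-2,5,8a-trimethyl-5-[(trimethylsilyl)ethynyl]octahydronaphthalen-1(2H)-one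
Product: 21 (4aS,5R,8aR)-2,5,8a-trimethyl-5-[(trimethylsilyl)ethynyl]-3,4,4a,5,6,7,8,8a-octahydronaphthalen-1-yl trifluoromethanesulfonate, via potassium enolate 20 (not isolated)
Conditions: KHMDS, THF, −78 → 0 °C; PhNTf2
Reagents that add atoms: N-phenylbis(trifluoromethanesulfonimide), O=S(=O)(N(c1ccccc1)S(=O)(=O)C(F)(F)F)C(F)(F)F
Why: Deprotonation of the remaining C2–H and O-sulfonylation give the only possible, tetrasubstituted enol triflate, as for 2,2,6-trimethylcyclohexanone.

**Step 13**
Reactants: 21 the enol triflate of step 12; 22 2-(chloromethyl)-1,4-dimethoxybenzene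
Product: 24 trimethyl{[(1R,4aR,8aR)-5-(2,5-dimethoxybenzyl)-1,4a,6-trimethyl-1,2,3,4,4a,7,8,8a-octahydronaphthalen-1-yl]ethynyl}silane, via benzylzinc chloride 23 (not isolated)
Conditions: 22, Zn, LiCl, THF, 25 °C; then 21, Pd(OAc)2 (3 mol%), SPhos (6 mol%), THF, 50 °C
Reagents that add atoms: none
Why: Negishi coupling of the hindered alkenyl triflate with the benzylic zinc reagent forms the sp2–sp3 bond without moving the tetrasubstituted double bond; the silyl alkyne is inert.

**Step 14**
Reactants: 24 the silyl alkyne of step 13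
Product: 25 (1R,4aR,8aS)-5-(2,5-dimethoxybenzyl)-1-ethynyl-1,4a,6-trimethyl-1,2,3,4,4a,7,8,8a-octahydronaphthalene
Conditions: K2CO3, MeOH, 20 °C
Reagents that add atoms: none
Why: Base-mediated methanolysis of the C(sp)–Si bond (protodesilylation) frees the terminal alkyne.

**Step 15**
Reactants: 25 the terminal alkyne of step 14; 10 (5aS,7R,9aS)-2,2,5a,7-tetramethyloctahydro-1-benzoxepin-6(2H)-one
Product: 28 tertiary propargylic alcohol (C6 of the benzoxepane bears OH cis to the C7 methyl and to O1, and the alkynyl group cis to the C5a methyl), via lithium acetylide 26 (not isolated), via cerium acetylide 27 (not isolated)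
Conditions: n-BuLi, THF, −78 °C; CeCl3, −78 °C; then 10, −78 → −20 °C
Reagents that add atoms: none
Why: The weakly basic cerium acetylide adds 1,2 to the hindered, enolisable ketone; the axial ring oxygen at C9a and the oxepane ring shield one face, so attack should be equatorial from the convex face, cis to the angular methyl, giving the axial tertiary alcohol cis to the C7 methyl.

**Step 16**
Reactants: 28 the propargylic alcohol of step 15
Product: 29 the corresponding 2-substituted 1,4-benzoquinone
Conditions: (NH4)2Ce(NO3)6, MeCN/H2O, 0 °C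
Reagents that add atoms: water, O
Why: Oxidative demethylation of the 1,4-dimethoxyarene (two one-electron oxidations, water adds, methanol leaves) gives the quinone; the electron-rich arene should be oxidised well before the tetrasubstituted alkene.

**Step 17**
Reactants: 29 the quinone of step 16
Product: 30 the hydroquinone with saturated two-carbon link (the free diphenol of the target)
Conditions: H2 (3 atm), Pd/C, EtOAc, 20 °C
Reagents that add atoms: none
Why: Hydrogenation over palladium should reduce the internal alkyne to the CH2–CH2 link and the quinone to the hydroquinone in one operation, while the tetrasubstituted ring alkene is too hindered to react.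

**Step 18**
Reactants: 30 the hydroquinone of step 17
Product: 31 CNP0125037.2, the bis(hydrogen sulfate) of 30
Conditions: SO3·pyridine, pyridine, 20 °C; then cation-exchange resin (H+ form), 0 °C
Reagents that add atoms: sulfur trioxide–pyridine complex, O=S(=O)([O-])[n+]1ccccc1
Why: O-Sulfation of both phenols; the tertiary alcohol, flanked by the quaternary C5a, should be too hindered to react.

**Compound list**

1 | 2-methylcyclopentane-1,3-dione | CC1C(=O)CCC1=O | starting material
2 | acrolein (prop-2-enal) | C=CC=O | starting material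
3 | 3-(1-methyl-2,5-dioxocyclopentyl)propanal | CC1(CCC=O)C(=O)CCC1=O | intermediate
4 | 2-methyl-2-(4-methylpent-3-en-1-yl)cyclopentane-1,3-dione | CC(C)=CCCC1(C)C(=O)CCC1=O | intermediate
5 | (2S,3S)-3-hydroxy-2-methyl-2-(4-methylpent-3-en-1-yl)cyclopentan-1-one (OH cis to the chain) | O=C1CC[C@H](O)[C@]1(C)CCC=C(C)C | intermediate
6 | (5aS,8aS)-2,2,5a-trimethyloctahydro-6H-cyclopenta[b]oxepin-6-one (cis-fused) | O=C1CC[C@@H]2OC(C)(C)CCC[C@@]21C | intermediate
7 | {[(5aS,8aS)-2,2,5a-trimethyl-3,4,5,5a,8,8a-hexahydro-2H-cyclopenta[b]oxepin-6-yl]oxy}trimethylsilane | C[Si](C)(C)OC1=CC[C@@H]2OC(C)(C)CCC[C@@]21C | intermediate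
8 | chlorocyclopropane: C6–C7 bond of 7 bridged by C(Cl)CH3, silyloxy on C6 (diastereomers at the cyclopropane carbons) | C[Si](C)(C)OC12C(C)(Cl)C1C[C@@H]1OC(C)(C)CCC[C@@]12C | intermediate
9 | (5aS,9aS)-2,2,5a,7-tetramethyl-3,4,5,5a,9,9a-hexahydro-1-benzoxepin-6(2H)-one | O=C1C(C)=CC[C@@H]2OC(C)(C)CCC[C@@]21C | intermediate
10 | (5aS,7R,9aS)-2,2,5a,7-tetramethyloctahydro-1-benzoxepin-6(2H)-one | O=C1[C@H](C)CC[C@@H]2OC(C)(C)CCC[C@@]21C | intermediate
11 | 5-chloropent-1-yne | C#CCCCCl | starting material
12 | 2-methylcyclohex-2-en-1-one | CC1=CCCCC1=O | starting material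
13 | (5-chloropent-1-en-2-yl)bis(2-methylpropyl)alumane | C=C(CCCCl)[Al](CC(C)C)CC(C)C | intermediate
14 | (2RS,3R)-3-(5-chloropent-1-en-2-yl)-2-methylcyclohexan-1-one | O=C1C(C)[C@H](C(=C)CCCCl)CCC1 | intermediate
15 | potassium enolate of 14 (C1=C2) | CC1=C([O-])CCC[C@H]1C(=C)CCCCl.[K+] | intermediate
16 | (4aS,8aR)-8a-methyl-5-methylideneoctahydronaphthalen-1(2H)-one (cis-fused) | O=C1[C@]2(C)CCCC(=C)[C@@H]2CCC1 | intermediate
17 | (4aS,5R,8aR)-5,8a-dimethyl-5-[(trimethylsilyl)ethynyl]octahydronaphthalen-1(2H)-one (alkynyl cis to angular methyl and ring-fusion H) | O=C1[C@]2(C)CCC[C@@](C)(C#C[Si](C)(C)C)[C@@H]2CCC1 | intermediate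
18 | lithium enolate of 17 (C1=C2) | [Li]OC1=CCC[C@H]2[C@](C)(C#C[Si](C)(C)C)CCC[C@@]12C | intermediate
19 | (2RS,4aS,5R,8aR)-2,5,8a-trimethyl-5-[(trimethylsilyl)ethynyl]octahydronaphthalen-1(2H)-one | O=C1[C@]2(C)CCC[C@@](C)(C#C[Si](C)(C)C)[C@@H]2CCC1C | intermediate
20 | potassium enolate of 19 (C1=C2) | CC1=C([O-])[C@]2(C)CCC[C@@](C)(C#C[Si](C)(C)C)[C@@H]2CC1.[K+] | intermediate
21 | (4aS,5R,8aR)-2,5,8a-trimethyl-5-[(trimethylsilyl)ethynyl]-3,4,4a,5,6,7,8,8a-octahydronaphthalen-1-yl trifluoromethanesulfonate | CC1=C(OS(=O)(=O)C(F)(F)F)[C@]2(C)CCC[C@@](C)(C#C[Si](C)(C)C)[C@@H]2CC1 | intermediate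
22 | 2-(chloromethyl)-1,4-dimethoxybenzene (2,5-dimethoxybenzyl chloride) | COc1ccc(OC)c(CCl)c1 | starting material
23 | (2,5-dimethoxybenzyl)zinc chloride | COc1ccc(OC)c(C[Zn]Cl)c1 | intermediate
24 | trimethyl{[(1R,4aR,8aR)-5-(2,5-dimethoxybenzyl)-1,4a,6-trimethyl-1,2,3,4,4a,7,8,8a-octahydronaphthalen-1-yl]ethynyl}silane | CC1=C(Cc2cc(OC)ccc2OC)[C@]2(C)CCC[C@@](C)(C#C[Si](C)(C)C)[C@@H]2CC1 | intermediate
25 | (1R,4aR,8aS)-5-(2,5-dimethoxybenzyl)-1-ethynyl-1,4a,6-trimethyl-1,2,3,4,4a,7,8,8a-octahydronaphthalene | CC1=C(Cc2cc(OC)ccc2OC)[C@]2(C)CCC[C@@](C)(C#C)[C@@H]2CC1 | intermediate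
26 | lithium acetylide of 25 | CC1=C(Cc2cc(OC)ccc2OC)[C@]2(C)CCC[C@@](C)(C#C[Li])[C@@H]2CC1 | intermediate
27 | dichlorocerium acetylide of 25 | CC1=C(Cc2cc(OC)ccc2OC)[C@]2(C)CCC[C@@](C)(C#C[Ce](Cl)Cl)[C@@H]2CC1 | intermediate
28 | propargylic alcohol: 25 joined through its alkyne terminus to C6 of the benzoxepane of 10 (OH cis to C7-Me and O1; alkynyl cis to C5a-Me) | CC1=C(Cc2cc(OC)ccc2OC)[C@]2(C)CCC[C@@](C)(C#C[C@@]3(O)[C@H](C)CC[C@@H]4OC(C)(C)CCC[C@@]43C)[C@@H]2CC1 | intermediate
29 | 2-substituted 1,4-benzoquinone from 28 | CC1=C(CC2=CC(=O)C=CC2=O)[C@]2(C)CCC[C@@](C)(C#C[C@@]3(O)[C@H](C)CC[C@@H]4OC(C)(C)CCC[C@@]43C)[C@@H]2CC1 | intermediate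
30 | hydroquinone with saturated CH2CH2 link (diphenol of the target) | CC1=C(Cc2cc(O)ccc2O)[C@]2(C)CCC[C@@](C)(CC[C@@]3(O)[C@H](C)CC[C@@H]4OC(C)(C)CCC[C@@]43C)[C@@H]2CC1 | intermediate
31 | CNP0125037.2, bis(hydrogen sulfate) of 30 | CC1=C(Cc2cc(OS(=O)(=O)O)ccc2OS(=O)(=O)O)[C@]2(C)CCC[C@@](C)(CC[C@@]3(O)[C@H](C)CC[C@@H]4OC(C)(C)CCC[C@@]43C)[C@@H]2CC1 | target

**Totals.** Total step count: 18. Longest linear sequence: 11 steps (steps 1–7 or 8–14, then 15–18).

**Steps most likely to fail**

Step 8. What may go wrong: slow or unselective transfer of the α-branched alkenyl group from aluminium to the α-substituted enone (competing isobutyl transfer, 1,2-addition, low enantioselectivity). The fallback replaces copper/aluminium by rhodium/boron. It sets out from 11 and 12: the alane 13 is quenched with methoxy(pinacolato)borane to give 2-(5-chloropent-1-en-2-yl)-4,4,5,5-tetramethyl-1,3,2-dioxaborolane F1. F1 is added to 12 in a Hayashi–Miyaura reaction ([Rh(cod)Cl]2, (R)-BINAP, aq. KOH, dioxane, 60 °C), for which (R)-BINAP is expected to give the 3R adduct. The route is rejoined at 14.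

Step 10. What may go wrong: capture of the tertiary radical on the concave face (wrong C5 epimer), or its reduction before it reaches the alkynyl sulfone.

Step 15. What may go wrong: enolisation of the hindered ketone, or attack of the slim acetylide along the axial trajectory, giving the C6 epimer. The fallback uses a bulkier sp3 organocerium, expected to prefer the equatorial trajectory more strongly. It sets out from 25: hydroboration–oxidation (dicyclohexylborane; NaOH, H2O2) gives the aldehyde F2, NaBH4 the alcohol F3, and I2/PPh3/imidazole the iodide F4. Iodine–lithium exchange (t-BuLi) gives the alkyllithium F5, which after transmetalation with CeCl3 adds to 10 to give the saturated tertiary alcohol F6. Oxidation with (NH4)2Ce(NO3)6 gives the quinone F7, and reduction with Na2S2O4 returns the route to 30.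

**Further compounds**

F1 | step 8 | 2-(5-chloropent-1-en-2-yl)-4,4,5,5-tetramethyl-1,3,2-dioxaborolane | C=C(CCCCl)B1OC(C)(C)C(C)(C)O1
F2 | step 15 | aldehyde: CH2CHO in place of the ethynyl group of 25 | CC1=C(Cc2cc(OC)ccc2OC)[C@]2(C)CCC[C@@](C)(CC=O)[C@@H]2CC1
F3 | step 15 | primary alcohol: CH2CH2OH in place of the ethynyl group of 25 | CC1=C(Cc2cc(OC)ccc2OC)[C@]2(C)CCC[C@@](C)(CCO)[C@@H]2CC1
F4 | step 15 | primary iodide: CH2CH2I in place of the ethynyl group of 25 | CC1=C(Cc2cc(OC)ccc2OC)[C@]2(C)CCC[C@@](C)(CCI)[C@@H]2CC1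
F5 | step 15 | alkyllithium from F4 | CC1=C(Cc2cc(OC)ccc2OC)[C@]2(C)CCC[C@@](C)(CC[Li])[C@@H]2CC1
F6 | step 15 | saturated tertiary alcohol, dimethyl ether of 30 | CC1=C(Cc2cc(OC)ccc2OC)[C@]2(C)CCC[C@@](C)(CC[C@@]3(O)[C@H](C)CC[C@@H]4OC(C)(C)CCC[C@@]43C)[C@@H]2CC1
F7 | step 15 | 1,4-benzoquinone corresponding to 30 | CC1=C(CC2=CC(=O)C=CC2=O)[C@]2(C)CCC[C@@](C)(CC[C@@]3(O)[C@H](C)CC[C@@H]4OC(C)(C)CCC[C@@]43C)[C@@H]2CC1
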